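(The numbers of this flask are those of an exercise, and the outcome is calculated.)

A small charge of starting material goes into each flask below, and the question is how much of the target made from it escapes the step that consumes target.

| flask | starting material | partner | protic impurity | temperature | time | remark |
|---|---|---|---|---|---|---|
| birch | 0.050 M | 0.0650 M | 0.0100 M | 55 °C | 30 min |  |
| oak | 0.050 M | 0.0650 M | 0.0100 M | −5 °C | 30 min |  |
| alder | 0.050 M | 0.0650 M | 0.0100 M | 25 °C | 30 min |  |
| cedar | 0.050 M | 0.0650 M | 0.0100 M |  | 30 min | at −5 °C until 20 min, from then on at 55 °C |

    starting material ⇌ open intermediate (K1 = 0.813, k1 = 0.00536 s⁻¹, Ea1 = 81.0 kJ mol⁻¹, ΔH1 = −12.0 kJ mol⁻¹)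
    partner → second intermediate (k2 = 0.00494 s⁻¹, Ea2 = 87.0 kJ mol⁻¹)
    open intermediate + second intermediate → target (k3 = 0.0795 M⁻¹ s⁻¹, Ea3 = 60.0 kJ mol⁻¹)
    starting material + protic impurity → quenched substrate (k4 = 1.91 M⁻¹ s⁻¹, Ea4 = 42.0 kJ mol⁻¹)
    2 starting material → homo dimer (k5 = 4.61 × 10⁻⁴ M⁻¹ s⁻¹, Ea5 = 82.0 kJ mol⁻¹)
    target → over-reaction product (k6 = 1.91 × 10⁻⁴ s⁻¹, Ea6 = 102 kJ mol⁻¹)
    (constants at 25 °C)

- percentages count the starting material that a species holds: one homo dimer counts as two
- a step written with two of one species runs at k times the square of its concentration and takes two of it each time
- the constants hold at 25 °C; other temperatures follow from the activation energies and enthalpies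

1. the best flask by share of target in all that became target or over-reaction product; "all alike" if 1.5 percentage points covers them all (birch / oak / alder / cedar / all alike)
2. share of target in all that became target or over-reaction product, birch
3. share of target in all that became target or over-reaction product, oak
4. share of target in all that became target or over-reaction product, alder
5. share of target in all that became target or over-reaction product, cedar

1. Here is the puzzle. Cedar stands at −5 °C for 20 min of its 30 min, yet its last 10.0 min at 55 °C weigh more on target than that long cold stretch.

2. Target is lost at a rate equal to the over-reaction's rate constant times c(target), so each target molecule decays with its own clock, whatever else the flask holds. That constant is 1.91 × 10⁻⁴ s⁻¹ at 25 °C. With its activation energy it becomes 0.00822 s⁻¹ at 55 °C and 1.91 × 10⁻⁶ s⁻¹ at −5 °C.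

3. Multiply that constant by the time held, and add up the stretches of a run. You get the number of target time constants the flask runs through. Oak holds 0.00344 of this ageing dose. Alder holds 0.344 and birch 14.8.

4. Cedar's hot stretch gives 4.93 and its cold stretch 0.00230, so the hot stretch holds nearly all of cedar's dose. That clears the puzzle: the clock counts rate constant times time, not time.

5. The asked share (a selectivity) is the average survival of target. Target born at the start survives as exp(−dose). Target born evenly through the run survives as (1 − exp(−dose))/dose. Even birth gives me birch 6.76 %, oak 99.8 %, alder 84.6 % and cedar 20.1 %. Birth at the start gives alder 70.9 % and cedar 0.721 %. I pick oak.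

6. The forecast names oak, with birch 0.002 %, oak 99.9 %, alder 81 % and cedar 3 %. Its grounds: “oak is best on selectivity even though it makes the least target”. Its alder and cedar stand lower than my even-birth values.

7. The simulation gives oak as best, with birch 0 %, oak 99.9 %, alder 80.6 % and cedar 3.20 %. Oak earned that share with 0.567 % target, while 63.5 % of the starting material still stood at 30.0 min. In cedar, target stood at 0.186 % at the change, 20.0 min, and by 30.0 min over-reaction product held 75.2 % beside 2.48 % target. Left for 300 min, oak's dose becomes 0.0344, even birth gives 98.3 %, and oak stands at 98.5 %. A neighbour like oak but kept at 20 °C has a dose of 0.170, even birth gives 91.9 %, and that flask reached 91.2 %.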